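A small charge of starting material in a larger charge of coupling partner, if the two react in one step, loses a share per minute set by the partner, so beta, with 0.210 M of partner, should run on the clock of the midnight run, which held 0.21 M.

| setting | midnight | beta | theta | alpha | gamma |
|---|---|---|---|---|---|
| starting material | 0.21 M | 0.14 M | 0.14 M | 0.14 M | 0.14 M |
| coupling partner | 0.21 M | 0.210 M | 0.210 M | 0.210 M | 0.210 M |
| temperature | 5 °C | 5 °C | −25 °C | −10 °C | 20 °C |
| remark | run made earlier |  |  |  |  |
| time |  | 40 min | 40 min | 40 min | 40 min |

- midnight (time / min: intermediate / %, target / %): 0.667: 1.9, 0; 1.33: 3.1, 0; 3.00: 5.5, 0; 8.00: 12.8, 0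

(standard deviation of a reading: 0.5 percentage points)

- the best flask by amount of intermediate, in percent of the starting material charged; "all alike" if 1.5 percentage points covers them all (beta / theta / alpha / gamma / all alike)
- amount of intermediate at the end, in percent of the starting material charged, beta
- amount of intermediate at the end, in percent of the starting material charged, theta
- amount of intermediate at the end, in percent of the starting material charged, alpha
- amount of intermediate at the end, in percent of the starting material charged, gamma

- the earlier runs do not show what temperature does; that part of a forecast is a guess

Solve the clock at both ends. At the short end, the share of starting material gone grows as t/τ; at the long end, what is left tends towards nothing. The exponential of a pseudo-first-order step joins the two, and the last midnight reading, with 12.8 % of intermediate at 8.00 min, gives τ: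

τ = t / ln(A_start / A_t) = 58.4 min

Call τ the filling time: the time in which the starting material falls by a factor e at this partner level, at 5 °C.

Now climb the ladder. The readings span 8.00 min, shorter than τ, so the intermediate climbs on a near-straight line, and target reads 0 %. With a scatter of 0.5 percentage points, that zero gives the onward step no clock of its own.

The next rung is the flask time of 40 min, also shorter than τ but of its order:

A_t / A_start = exp(−t/τ) = 50.4 %

My reckoning for beta therefore leaves 50.4 % of the starting material, and the intermediate stands below a ceiling of 49.6 %, about half of the charge. I ignore the slowing as partner is used. The runs give no τ at the other temperatures.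

The forecast gave 38 % for beta, 5 % for theta, 14 % for alpha and 60 % for gamma, and said: “Gamma is probably the best flask”.

The flasks end at 28.9 % in beta, 2.49 % in theta, 13.1 % in alpha and 5.08 % in gamma, so beta holds the most intermediate. At 40.0 min, beta holds 11.4 % of decomposed reagent, more than its 4.02 % of target. Beta keeps 52.2 % of its starting material, against the 50.4 % reckoned from τ, so 47.8 % has reacted; with 28.9 % standing as intermediate, 19 points lie beyond the intermediate in beta.

    starting material + coupling partner → intermediate (k = 0.00160 /M/s, Ea = 66.0 kJ/mol)
    intermediate → target (k = 1.50 × 10⁻⁴ /s, Ea = 84.0 kJ/mol)
    coupling partner + target → over-reaction product (k = 0.00470 /M/s, Ea = 51.0 kJ/mol)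
    intermediate → decomposed reagent (k = 2.30 × 10⁻⁴ /s, Ea = 78.0 kJ/mol)
    target ⇌ isomer of the product (K = 1.10, k = 4.90 × 10⁻⁵ /s, Ea = 86.0 kJ/mol, ΔH = −3.00 kJ/mol)
    (constants at 5 °C)

Take a flask like theta kept at 0 °C. Spread evenly over the degrees, the factor 140 by which the first step speeds up from the coldest to the hottest flask stretches τ to 101 min, so 67.2 % of the starting material should remain at 40 min, under a ceiling of 32.8 % for intermediate. That flask keeps 66 % of its starting material and holds 26.3 % of intermediate.

The data come from a simulation with constants of no real substance, and the scatter is random.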